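## The problem

Compound 23 is the (E)-ferulate of the secondary C8 hydroxyl of a guai-1(10)-ene-8,11-diol. Guaiane numbering is used throughout. The five-membered ring is C1–C5 with a methyl on C4. The seven-membered ring is C1, C5, C6, C7, C8, C9, C10, with the hydroxyisopropyl carbon C11 on C7, the ester oxygen on C8 and the methyl C14 on C10. The two rings share the C1–C5 bond, and since C1 is one end of the tetrasubstituted C1=C10 double bond, the ring fusion has a single stereocentre, C5. Four stereocentres (4S, 5S, 7S, 8S) must be set: H4, H5 and H7 lie on the face of the C8 oxygen, and C11 is trans to that oxygen. The C4/C5 pair is separated from the C7/C8 pair by the C6 methylene, so in a flexible cycloheptene neither pair can be expected to control the other. The alkene must sit at C1=C10 and not in one of the easily reached isomeric positions. The tertiary C11 alcohol ionises under acid, and the feruloyl group (free phenol, conjugated E-alkene, ester) would not survive hydrogenation, organometallic reagents or strong base, so it must be attached last. The enabling feature is that the C8 oxygen is 1,4 to C1 across the seven-membered ring. A C1–O–C8 ether makes the carbocycle an 8-oxabicyclo[3.2.1]octane, the ring system formed when a six-membered cyclic carbonyl ylide adds to an alkene. That bridge oxygen is the future ester oxygen, a rigid marker of the face to which H4, H5 and H7 must go, and a leaving group on C1 whose loss toward C10 fixes the double bond.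

## Retrosynthesis

**Ester bond at C8.** The acyl–oxygen bond of the C8 ester is cut first: 23 comes from its phenol silyl ether 22, and 22 from diol 17 and the silyl-protected acid 20, one step from ferulic acid 18. This cut is preferred to a displacement at C8 because the C8–O bond, and with it the stereocentre, is never touched. It also keeps the sensitive aromatic half out of all terpene chemistry. Diol 17 has fifteen carbons and no aromatic ring. The forward acylation only has to prefer a secondary over a tertiary hydroxyl, but it must cope with the bulk of the neighbouring hydroxyisopropyl group.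

**C10–C14 bond and the C1=C10 alkene.** The C10 methyl of 17 is disconnected to alkenyl sulfone 16, which carries a phenylsulfonyl group where the methyl will stand. Compound 16 is the ring-opened form of the oxygen-bridged sulfone 15, so the C1=C10 π bond is traded for a C1–O bond and a C10–H bond. Dehydration of a C10 carbinol would give positional mixtures, and a metathesis closure would have to form a tetrasubstituted alkene in the ring-closing event. The sulfone instead marks C10, acidifies H10 so that the C1 oxygen leaves by an E1cB path, and then acts as the leaving group for a methyl cross-coupling. Precursor 15 has no alkene and a rigid core. The forward steps must remove H10 without letting the new double bond migrate, and must couple at a hindered alkenyl carbon.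

**C–H bonds at C4, C5, C6 and C7.** Four hydrogens are removed from 15 to give diene 14 (C4=C5 and C6=C7). The hydrogenation is placed here, while the bridge is intact, because the bicyclic frame distinguishes the two faces of the diene. The bridge-oxygen face is open and carries two donor oxygens (the bridge ether and the C11 hydroxyl). The other face is covered by the C9–C10 bridge. After bridge opening the same reduction would have to be controlled in a flexible ring and would compete with the C1=C10 alkene. The forward reaction must reduce a tetrasubstituted alkene completely and from one face.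

**C7–C11 and the two C11–methyl bonds.** The hydroxyisopropyl group is taken off in three stages: tertiary alcohol 14 from methyl ester 12 (two C–CH3 bonds), 12 from enol triflate 11 (the C7–C11 bond), and 11 from ketone 9. Enolisation of 9 can only go toward C6 because C8 is a bridgehead, so the position of the new C6=C7 bond is unambiguous. Routes through a vinyl anion at C7 were rejected because the strong bases they need would deprotonate C10 and open the bridge too early. Ketone 9 has eleven skeletal carbons and three stereocentres, of which only the linked pair C1/C8 matters. The forward sequence needs reagents of low basicity throughout.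

**C8–O, C8–C9 and C1–C10: the key disconnection.** Cutting the two carbon–carbon bonds of the oxolane ring in 9 gives phenyl vinyl sulfone 7 and the cyclic carbonyl ylide 8. Cutting the C8–O bond of 8 gives the acyclic diazoketone 6. This single disconnection removes the seven-membered ring and all stereocentres, and leads to an achiral cyclopentenone with a three-carbon side chain. It is preferred to closing the seven-membered ring by a separate C–C bond formation because ring, C8 oxygen and sulfone handle are installed together. The forward reaction must form the ylide at the enone oxygen, add the sulfone with the sulfonyl carbon on C1, react at C1 rather than at the vinylogous position C4, and do so under control of a chiral dirhodium carboxylate.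

**The diazoketone.** Compound 6 is the diazomethyl ketone of acid 4 (C7–C8 bond). Acid 4 is the aldol condensation product of keto ester 3 (C4=C5 bond), and 3 is the conjugate-addition product of aldehyde 1 and enone 2 (C1–C2 bond). Each cut removes one bond by a classical reaction, and the two starting materials are bulk chemicals.

## Roads not taken

**Alternative 1:** The cut is at C8, treated as an acyl-anion linchpin, with the C7–C8 and C8–C9 bonds formed in one flask and the seven-membered ring left open. In the forward key step lithiated 1,3-dithiane A3 opens the enantiopure trisubstituted epoxide A2 at its secondary carbon C7 with inversion, freeing the C11 alkoxide. After a second lithiation at C8 the same pot is alkylated with methallyl bromide A4 to give A1.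
- Merits: C7 and C11 come from one epoxide of secure configuration, and three fragments are joined in a single operation by dependable dithiane chemistry.
- Weak points: no ring closes. The seven-membered ring must then be closed by metathesis between the two 1,1-disubstituted alkenes of A1 to form the tetrasubstituted C1=C10 bond, one of the least favourable cases for that reaction. The second lithiation occurs beside a branched, alkoxide-bearing carbon. C8 emerges at the ketone level and must be reduced with control from C7 alone. The C4/C5 stereocentres of the cyclopentane in A2 have to be made separately.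
- Comparison: Alternative 1 is better in that its absolute configuration rests on a well-understood epoxide and not on an untested catalyst–substrate pair. Against this, the adopted plan obtains the ring, the C8 oxygen in its final configuration and the alkene position from one cycloaddition, and C8 never passes through a ketone.

**Alternative 2:** The cut is the C1–C5 bond of the guaiane, which in the forward sense arises from the C5–C10 bond of a eudesmane. Buffered solvolysis of tosylate A6 (equatorial at C1 of a trans-fused decalin, with the 8,11-diol masked as an acetonide) lets the antiperiplanar C5–C10 bond migrate to C1 in a Wagner–Meerwein shift. The resulting C10 cation loses H1 to give the hydroazulene A5.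
- Merits: the stereocentres are set on a chair decalin with predictable conformational control. One step creates both ring sizes and the C1=C10 alkene, and only acetonide removal and acylation remain afterwards.
- Weak points: A6 is itself a six-stereocentre target needing a long decalin synthesis. The C10 cation can lose a proton toward C1, C9 or C14, so alkene mixtures are likely. The C8 oxygen, two bonds from the cationic centre, slows ionisation and may divert it.
- Comparison: in security of relative configuration and brevity of endgame Alternative 2 is superior. The adopted plan answers with a three-step achiral precursor and an alkene position fixed by the sulfone and not by the regiochemistry of a proton loss.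

**Alternative 3:** The cut is the C8–C9 bond, with a hydrogen added to C5. A zerovalent nickel–phosphine catalyst and a trialkylsilane couple the aldehyde carbon C8 of dienal A8 to the terminal carbon C9 of its 1-isopropenylcyclopentene diene while hydride goes to C5. This closes the seven-membered ring with C1=C10 in place and the C8 oxygen silylated, giving A7.
- Merits: this is the most convergent road. Ring, two stereocentres (C5, C8) and the alkene arise in one catalytic step, and only desilylation and acylation follow. No sulfone has to be removed.
- Weak points: a seven-membered closure onto a hindered diene whose internal carbon is fully substituted is demanding. Induction at C5 and C8 must come from C4 and C7 through a flexible tether, and 1,2-addition or simple diene reduction may compete. A8 needs C4 and C7 set independently and is an α-branched aldehyde prone to epimerisation at C7.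
- Comparison: Alternative 3 is clearly better in step economy after ring closure. The adopted plan sets against it an achiral precursor and the delivery of C4, C5 and C7 together from a rigid bicyclic template instead of through open-chain induction.

Key step: step 4

Assumption: one enantiomer of Rh2(BPTV)4 is taken to give the (1S,8S) bridge; either can be had from the corresponding valine, and the sense of induction is to be established on the first run.

## Route

Step 1
Reactants: 1 methyl 4-oxobutanoate; 2 but-3-en-2-one
Product: 3 methyl 4,7-dioxooctanoate
Conditions: 3-benzyl-5-(2-hydroxyethyl)-4-methylthiazolium chloride (10 mol%), Et3N, EtOH, 80 °C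
Reagents that add atoms: none
Why: Stetter reaction: the thiazolium-derived carbene turns the aldehyde into an acyl-anion equivalent that adds 1,4 to the enone and gives the 1,4-diketone directly; aliphatic aldehydes with methyl vinyl ketone are the standard case and the remote ester is inert.

Step 2
Reactants: 3 methyl 4,7-dioxooctanoate
Product: 4 (2-methyl-5-oxocyclopent-1-en-1-yl)acetic acid
Conditions: aq. NaOH (2 M), 80 °C; then HCl to pH 2
Reagents that add atoms: sodium hydroxide, `[Na+].[OH-]` (oxygen of the carboxylic acid)
Why: Intramolecular aldol condensation of a 1,4-diketone (the cyclisation used for 2,3-dialkylcyclopentenones such as dihydrojasmone): the methylene next to the internal ketone attacks the methyl ketone and dehydration gives the more stable tetrasubstituted enone. The methyl ester is saponified in the same pot.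

Step 3
Reactants: 4 (2-methyl-5-oxocyclopent-1-en-1-yl)acetic acid
Product: 6 1-diazo-3-(2-methyl-5-oxocyclopent-1-en-1-yl)propan-2-one, via mixed carbonic anhydride 5 (not isolated)
Conditions: i-BuOCOCl, N-methylmorpholine, THF, −15 °C; then CH2N2, Et2O, 0 °C
Reagents that add atoms: isobutyl chloroformate, `CC(C)COC(=O)Cl` (its atoms stay in 5 only); diazomethane, `C=[N+]=[N-]`
Why: Acylation of diazomethane by a mixed anhydride, the first stage of the Arndt–Eistert sequence. The cold mixed anhydride avoids the cyclic pseudo-chloride that a γ-keto acid chloride can form, and the tetrasubstituted enone is too hindered to add diazomethane at 0 °C.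

Step 4
Reactants: 6 1-diazo-3-(2-methyl-5-oxocyclopent-1-en-1-yl)propan-2-one; 7 phenyl vinyl sulfone
Product: 9 (1S,8S,10R)-1,8-epoxy-10-(phenylsulfonyl)-11,12,13,14-tetranorguai-4-en-7-one, via cyclic carbonyl ylide 8 (not isolated)
Conditions: Rh2(BPTV)4 (dirhodium tetrakis[N-(2,3-naphthalenedicarbonyl)valinate], 1 mol%; the enantiomer that delivers the (1S,8S) bridge), 7 (4 equiv), PhCF3, 0 °C, slow addition of 6
Reagents that add atoms: none
Why: The divalent rhodium catalyst expels N2 from 6 to give an electrophilic carbenoid at C8, which is captured by a lone pair of the C1 enone oxygen in a six-membered ring closure (C8, O, C1, C5, C6, C7) to form carbonyl ylide 8. Ylide 8 then adds to 7 in a concerted suprafacial 4π+2π dipolar cycloaddition that forms C8–C9 and C1–C10; the closest known reaction type is the rhodium-carbenoid carbonyl ylide formation and [3+2] cycloaddition of 1-diazo-2,5-diones, including enantioselective versions with chiral dirhodium carboxylates. This one event closes the five-membered oxolane (O, C1, C10, C9, C8) and the seven-membered carbocycle (C1, C5, C6, C7, C8, C9, C10). C1 and C8 are set together, the bridge being necessarily cis, and their absolute sense is controlled by the chiral carboxylate ligands, which shield one face of the rhodium-associated ylide. C10 results from approach with the sulfonyl group on the side of the bridge oxygen and is of no consequence because it is erased in step 9. The regiochemistry needed is secured by the polarisation of the dipole: the acyl-stabilised, enolate-like C8 terminus bonds to the unsubstituted β-carbon of the acceptor, so the sulfonyl carbon ends on C1. Addition through the vinylogous position C4 would be an eight-electron suprafacial process at a remote, fully substituted carbon and should not compete. Excess 7 and slow addition of 6 suppress ylide dimerisation and proton transfer from C2.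

Step 5
Reactants: 9 (1S,8S,10R)-1,8-epoxy-10-(phenylsulfonyl)-11,12,13,14-tetranorguai-4-en-7-one
Product: 11 (1S,8S,10R)-1,8-epoxy-10-(phenylsulfonyl)-11,12,13,14-tetranorguaia-4,6-dien-7-yl trifluoromethanesulfonate, via potassium dienolate 10 (not isolated)
Conditions: KN(SiMe3)2 (1.05 equiv), THF, −78 °C; then PhNTf2, −78 to 0 °C
Reagents that add atoms: N-phenylbis(trifluoromethanesulfonimide), `O=S(=O)(N(c1ccccc1)S(=O)(=O)C(F)(F)F)C(F)(F)F`; KN(SiMe3)2, `C[Si](C)(C)N([K])[Si](C)(C)C` (potassium in 10 only)
Why: Enol triflate formation: only C6 can be deprotonated because C8 is a bridgehead, and this doubly activated proton is far more acidic than H10 next to the sulfone, so one equivalent of base at −78 °C gives dienolate 10 without opening the bridge. The triflimide then sulfonylates the enolate oxygen.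

Step 6
Reactants: 11 (1S,8S,10R)-1,8-epoxy-10-(phenylsulfonyl)-11,12,13,14-tetranorguaia-4,6-dien-7-yl trifluoromethanesulfonate
Product: 12 methyl (1S,8S,10R)-1,8-epoxy-10-(phenylsulfonyl)-12,13,14-trinorguaia-4,6-dien-11-oate
Conditions: Pd(OAc)2 (5 mol%), Ph2P(CH2)3PPh2, CO (1 atm), Et3N, MeOH–DMF, 50 °C
Reagents that add atoms: carbon monoxide, `[C-]#[O+]`; methanol, `CO`
Why: Palladium-catalysed alkoxycarbonylation of an enol triflate: zerovalent palladium inserts into the C7–O bond, CO insertion and methanolysis give the dienoate and create the C7–C11 bond. Sulfone, ether bridge and tetrasubstituted alkene are inert.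

Step 7
Reactants: 12 methyl (1S,8S,10R)-1,8-epoxy-10-(phenylsulfonyl)-12,13,14-trinorguaia-4,6-dien-11-oate
Product: 14 (1S,8S,10R)-1,8-epoxy-10-(phenylsulfonyl)-14-norguaia-4,6-dien-11-ol, via methyl ketone 13 (not isolated)
Conditions: MeMgBr (4 equiv), CeCl3, THF, −78 to 0 °C
Reagents that add atoms: methylmagnesium bromide, `C[Mg]Br`
Why: Double 1,2-addition of a methyl organometallic to an ester through ketone 13. The weakly basic, oxophilic cerium reagent suppresses conjugate addition to the dienoate and deprotonation at C10, which would open the bridge too early.

Step 8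
Reactants: 14 (1S,8S,10R)-1,8-epoxy-10-(phenylsulfonyl)-14-norguaia-4,6-dien-11-ol
Product: 15 (1S,4S,5S,7S,8S,10R)-1,8-epoxy-10-(phenylsulfonyl)-14-norguaian-11-ol
Conditions: [Ir(cod)(PCy3)(py)]PF6 (10 mol%), H2 (1–4 atm), CH2Cl2, rt
Reagents that add atoms: none
Why: Hydroxyl- and ether-directed homogeneous hydrogenation with a cationic iridium catalyst of the type that also reduces tetrasubstituted alkenes. Iridium held by the C11 hydroxyl and the bridge oxygen delivers all four hydrogens to the bridge-oxygen face, which is also the open face opposite the C9–C10 bridge. This places H4, H5 and H7 cis to the C8 oxygen and sets 4S, 5S and 7S.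

Step 9
Reactants: 15 (1S,4S,5S,7S,8S,10R)-1,8-epoxy-10-(phenylsulfonyl)-14-norguaian-11-ol
Product: 16 (4S,5S,7S,8S)-10-(phenylsulfonyl)-14-norguai-1(10)-ene-8,11-diol
Conditions: LiN(i-Pr)2 (2.2 equiv), THF, −78 to −20 °C; aq. NH4Cl
Reagents that add atoms: none
Why: E1cB β-elimination, as in the base-induced opening of oxabicyclic sulfones: after the hydroxyl is deprotonated, the second equivalent of amide removes H10 and the α-sulfonyl carbanion expels the C1 alkoxide. C8 keeps its oxygen and configuration, and the alkene can only form at C1=C10.

Step 10
Reactants: 16 (4S,5S,7S,8S)-10-(phenylsulfonyl)-14-norguai-1(10)-ene-8,11-diol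
Product: 17 (4S,5S,7S,8S)-guai-1(10)-ene-8,11-diol (8-hydroxybulnesol)
Conditions: Ni(acac)2 (15 mol%), MeMgBr (6 equiv), THF, 0 to 50 °C
Reagents that add atoms: methylmagnesium bromide, `C[Mg]Br`
Why: Nickel-catalysed Kumada-type cross-coupling of an alkenyl sulfone with a Grignard reagent that has no β-hydrogen: low-valent nickel formed in the flask inserts into the alkenyl C–S bond and the sulfonyl group is replaced by methyl without moving the double bond. The two hydroxyls are carried as magnesium alkoxides.

Step 11
Reactants: 18 ferulic acid
Product: 20 (E)-3-[4-(tert-butyldimethylsilyloxy)-3-methoxyphenyl]prop-2-enoic acid, via bis-silylated ferulate 19 (not isolated)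
Conditions: TBSCl (2.3 equiv), imidazole, DMF, rt; then AcOH–THF–H2O, rt
Reagents that add atoms: tert-butyldimethylsilyl chloride, `CC(C)(C)[Si](C)(C)Cl`
Why: Silylation of phenol and acid, then selective hydrolysis of the labile silyl ester under mildly acidic conditions that leave the aryl silyl ether. The phenol is masked because it would compete as a nucleophile in the esterification.

Step 12
Reactants: 17 (4S,5S,7S,8S)-guai-1(10)-ene-8,11-diol; 20 (E)-3-[4-(tert-butyldimethylsilyloxy)-3-methoxyphenyl]prop-2-enoic acid
Product: 22 (4S,5S,7S,8S)-11-hydroxyguai-1(10)-en-8-yl (E)-3-[4-(tert-butyldimethylsilyloxy)-3-methoxyphenyl]prop-2-enoate, via Yamaguchi mixed anhydride 21 (not isolated)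
Conditions: 2,4,6-Cl3C6H2COCl, Et3N, THF, rt; then 17, DMAP, toluene, rt to 40 °C
Reagents that add atoms: 2,4,6-trichlorobenzoyl chloride, `O=C(Cl)c1c(Cl)cc(Cl)cc1Cl` (its atoms stay in 21 only)
Why: Yamaguchi esterification: the mixed anhydride is attacked at the cinnamoyl carbonyl under DMAP catalysis by the secondary C8 hydroxyl, while the tertiary C11 hydroxyl does not react. The C8–O bond is not broken, so 8S is retained.

Step 13
Reactants: 22 (4S,5S,7S,8S)-11-hydroxyguai-1(10)-en-8-yl (E)-3-[4-(tert-butyldimethylsilyloxy)-3-methoxyphenyl]prop-2-enoate
Product: 23 (4S,5S,7S,8S)-11-hydroxyguai-1(10)-en-8-yl (E)-3-(4-hydroxy-3-methoxyphenyl)prop-2-enoate (CNP0241038.1)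
Conditions: Bu4NF, AcOH, THF, 0 °C
Reagents that add atoms: none
Why: Fluoride-induced cleavage of an aryl silyl ether, which is fast at 0 °C. Buffering with acetic acid keeps the medium from attacking the cinnamate ester or isomerising the tetrasubstituted alkene.

## Compound list

```
1 | methyl 4-oxobutanoate | COC(=O)CCC=O | starting material
2 | but-3-en-2-one (methyl vinyl ketone) | CC(=O)C=C | starting material
3 | methyl 4,7-dioxooctanoate | COC(=O)CCC(=O)CCC(C)=O | intermediate
4 | (2-methyl-5-oxocyclopent-1-en-1-yl)acetic acid | OC(=O)CC1=C(C)CCC1=O | intermediate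
5 | isobutyl carbonic (2-methyl-5-oxocyclopent-1-en-1-yl)acetic anhydride | CC(C)COC(=O)OC(=O)CC1=C(C)CCC1=O | intermediate (not isolated)
6 | 1-diazo-3-(2-methyl-5-oxocyclopent-1-en-1-yl)propan-2-one | [N-]=[N+]=CC(=O)CC1=C(C)CCC1=O | intermediate
7 | phenyl vinyl sulfone | C=CS(=O)(=O)c1ccccc1 | starting material
8 | six-membered cyclic carbonyl ylide of 6 (carbanion at C8, oxocarbenium at C1, C4=C5 and C7 ketone retained) | O=C1CC2=C(C)CCC2=[O+][CH-]1 | intermediate (not isolated)
9 | (1S,8S,10R)-1,8-epoxy-10-(phenylsulfonyl)-11,12,13,14-tetranorguai-4-en-7-one (C1–O–C8 bridge, sulfonyl on the bridge-oxygen side) | O=C1CC2=C(C)CC[C@]23O[C@H]1C[C@H]3S(=O)(=O)c1ccccc1 | intermediate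
10 | potassium (1S,8S,10R)-1,8-epoxy-10-(phenylsulfonyl)-11,12,13,14-tetranorguaia-4,6-dien-7-olate | [K+].[O-]C1=CC2=C(C)CC[C@]23O[C@H]1C[C@H]3S(=O)(=O)c1ccccc1 | intermediate (not isolated)
11 | (1S,8S,10R)-1,8-epoxy-10-(phenylsulfonyl)-11,12,13,14-tetranorguaia-4,6-dien-7-yl trifluoromethanesulfonate | O=S(=O)(OC1=CC2=C(C)CC[C@]23O[C@H]1C[C@H]3S(=O)(=O)c1ccccc1)C(F)(F)F | intermediate
12 | methyl (1S,8S,10R)-1,8-epoxy-10-(phenylsulfonyl)-12,13,14-trinorguaia-4,6-dien-11-oate | COC(=O)C1=CC2=C(C)CC[C@]23O[C@H]1C[C@H]3S(=O)(=O)c1ccccc1 | intermediate
13 | (1S,8S,10R)-1,8-epoxy-10-(phenylsulfonyl)-13,14-dinorguaia-4,6-dien-11-one (C7 acetyl) | CC(=O)C1=CC2=C(C)CC[C@]23O[C@H]1C[C@H]3S(=O)(=O)c1ccccc1 | intermediate (not isolated)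
14 | (1S,8S,10R)-1,8-epoxy-10-(phenylsulfonyl)-14-norguaia-4,6-dien-11-ol | CC(C)(O)C1=CC2=C(C)CC[C@]23O[C@H]1C[C@H]3S(=O)(=O)c1ccccc1 | intermediate
15 | (1S,4S,5S,7S,8S,10R)-1,8-epoxy-10-(phenylsulfonyl)-14-norguaian-11-ol (H4, H5, H7 on the bridge-oxygen face) | CC(C)(O)[C@H]1C[C@H]2[C@@H](C)CC[C@]23O[C@H]1C[C@H]3S(=O)(=O)c1ccccc1 | intermediate
16 | (4S,5S,7S,8S)-10-(phenylsulfonyl)-14-norguai-1(10)-ene-8,11-diol | O[C@H]1CC(S(=O)(=O)c2ccccc2)=C3CC[C@H](C)[C@@H]3C[C@@H]1C(C)(C)O | intermediate
17 | (4S,5S,7S,8S)-guai-1(10)-ene-8,11-diol (8-hydroxybulnesol) | O[C@H]1CC(C)=C2CC[C@H](C)[C@@H]2C[C@@H]1C(C)(C)O | intermediate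
18 | ferulic acid, (E)-3-(4-hydroxy-3-methoxyphenyl)prop-2-enoic acid | COc1cc(/C=C/C(=O)O)ccc1O | starting material
19 | tert-butyldimethylsilyl (E)-3-[4-(tert-butyldimethylsilyloxy)-3-methoxyphenyl]prop-2-enoate | COc1cc(/C=C/C(=O)O[Si](C)(C)C(C)(C)C)ccc1O[Si](C)(C)C(C)(C)C | intermediate (not isolated)
20 | (E)-3-[4-(tert-butyldimethylsilyloxy)-3-methoxyphenyl]prop-2-enoic acid | COc1cc(/C=C/C(=O)O)ccc1O[Si](C)(C)C(C)(C)C | intermediate
21 | (E)-3-[4-(tert-butyldimethylsilyloxy)-3-methoxyphenyl]prop-2-enoic 2,4,6-trichlorobenzoic anhydride | COc1cc(/C=C/C(=O)OC(=O)c2c(Cl)cc(Cl)cc2Cl)ccc1O[Si](C)(C)C(C)(C)C | intermediate (not isolated)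
22 | (4S,5S,7S,8S)-11-hydroxyguai-1(10)-en-8-yl (E)-3-[4-(tert-butyldimethylsilyloxy)-3-methoxyphenyl]prop-2-enoate | COc1cc(/C=C/C(=O)O[C@H]2CC(C)=C3CC[C@H](C)[C@@H]3C[C@@H]2C(C)(C)O)ccc1O[Si](C)(C)C(C)(C)C | intermediate
23 | (4S,5S,7S,8S)-11-hydroxyguai-1(10)-en-8-yl (E)-3-(4-hydroxy-3-methoxyphenyl)prop-2-enoate (CNP0241038.1) | COc1cc(/C=C/C(=O)O[C@H]2CC(C)=C3CC[C@H](C)[C@@H]3C[C@@H]2C(C)(C)O)ccc1O | target
```

## Step count and least certain steps

Total: 13 steps. Longest linear sequence: 12 steps (steps 1–10, 12 and 13); step 11 is a one-step side branch.

**Step 4 (key step).** The most likely failure is loss of enantiocontrol. If the ylide leaves the chiral rhodium centre before it meets the sulfone, the free dipole adds without facial preference. A moderately reactive dipolarophile also leaves time for proton transfer from C2 or dimerisation. The fallback moves the stereocontrol from the catalyst to the dipolarophile. It sets out from 6: decomposition with achiral Rh2(OAc)4 in the presence of the enantiopure reagent (R)-phenyl vinyl sulfoxide F1 should give, by the same C8–O, C8–C9 and C1–C10 bond formation, the sulfinyl cycloadduct (1S,8S,10R)-1,8-epoxy-10-[(R)-phenylsulfinyl]-11,12,13,14-tetranorguai-4-en-7-one F2. Its facial diastereomer is separable at this stage. Chemoselective oxidation at sulfur (Pr4N[RuO4] as catalyst with N-methylmorpholine N-oxide, which spares the tetrasubstituted alkene) then erases the sulfur stereocentre and returns to the route at 9.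

**Step 8.** The risk is incomplete reduction of the tetrasubstituted C4=C5 bond, or iridium-hydride-mediated migration of that bond before reduction, which would erode the configuration at C4. The fallback replaces directed delivery by steric approach control plus thermodynamic correction. It sets out from ester 12: hydrogenation over a heterogeneous catalyst (H2, Rh/Al2O3, EtOAc) from the open bridge-oxygen face should give the saturated ester methyl (1S,4S,5S,7S,8S,10R)-1,8-epoxy-10-(phenylsulfonyl)-12,13,14-trinorguaian-11-oate F3. Any C7 epimer can be equilibrated with NaOMe in MeOH to this isomer, in which the ester is equatorial and trans to the bridge oxygen. Addition of MeMgBr/CeCl3 to F3 returns to the route at 15.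

**Step 10.** The risk is slow insertion of nickel into the hindered, tetrasubstituted alkenyl C–S bond, with competing cleavage of the S–phenyl bond or base-induced migration of the alkene to an allyl sulfone. The fallback brings the methyl in with the dipolarophile and removes the sulfone reductively. It sets out from 6: cycloaddition under the step 4 conditions with 2-(phenylsulfonyl)propene F4 should give (1S,8S,10R)-1,8-epoxy-10-(phenylsulfonyl)-11,12,13-trinorguai-4-en-7-one F5, which already carries C14 (either C10 epimer serves). The operations of steps 5 to 8 then lead through the enol triflate F6, the methyl ester F7 and the dienol F8 to the saturated β-alkoxy sulfone (1S,4S,5S,7S,8S,10R)-1,8-epoxy-10-(phenylsulfonyl)norguaian-11-ol F9. Reductive β-elimination of the Julia–Lythgoe type (SmI2 with HMPA, or sodium amalgam in buffered MeOH) cleaves the C10–S bond and expels the C1 oxygen, returning to the route at 17. This fallback also avoids step 9.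

**Step 12.** The risk is slow acylation of the C8 hydroxyl, which is flanked by the hydroxyisopropyl group; forcing conditions could dehydrate the tertiary alcohol. The fallback builds the cinnamate alkene on the terpene. It sets out from 17: the small acid (diethoxyphosphoryl)acetic acid with a carbodiimide acylates even hindered alcohols and should give (4S,5S,7S,8S)-11-hydroxyguai-1(10)-en-8-yl (diethoxyphosphoryl)acetate F10. A Horner–Wadsworth–Emmons reaction of F10 with commercial 4-(tert-butyldimethylsilyloxy)-3-methoxybenzaldehyde (LiCl, DBU, MeCN) forms the E-alkene and returns to the route at 22.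

## Further compounds

```
F1 | step 4 | (R)-phenyl vinyl sulfoxide | C=C[S@@](=O)c1ccccc1
F2 | step 4 | (1S,8S,10R)-1,8-epoxy-10-[(R)-phenylsulfinyl]-11,12,13,14-tetranorguai-4-en-7-one | O=C1CC2=C(C)CC[C@]23O[C@H]1C[C@H]3[S@@](=O)c1ccccc1
F3 | step 8 | methyl (1S,4S,5S,7S,8S,10R)-1,8-epoxy-10-(phenylsulfonyl)-12,13,14-trinorguaian-11-oate | COC(=O)[C@H]1C[C@H]2[C@@H](C)CC[C@]23O[C@H]1C[C@H]3S(=O)(=O)c1ccccc1
F4 | step 10 | 2-(phenylsulfonyl)propene | C=C(C)S(=O)(=O)c1ccccc1
F5 | step 10 | (1S,8S,10R)-1,8-epoxy-10-(phenylsulfonyl)-11,12,13-trinorguai-4-en-7-one | O=C1CC2=C(C)CC[C@]23O[C@H]1C[C@@]3(C)S(=O)(=O)c1ccccc1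
F6 | step 10 | (1S,8S,10R)-1,8-epoxy-10-(phenylsulfonyl)-11,12,13-trinorguaia-4,6-dien-7-yl trifluoromethanesulfonate | O=S(=O)(OC1=CC2=C(C)CC[C@]23O[C@H]1C[C@@]3(C)S(=O)(=O)c1ccccc1)C(F)(F)F
F7 | step 10 | methyl (1S,8S,10R)-1,8-epoxy-10-(phenylsulfonyl)-12,13-dinorguaia-4,6-dien-11-oate | COC(=O)C1=CC2=C(C)CC[C@]23O[C@H]1C[C@@]3(C)S(=O)(=O)c1ccccc1
F8 | step 10 | (1S,8S,10R)-1,8-epoxy-10-(phenylsulfonyl)guaia-4,6-dien-11-ol | CC(C)(O)C1=CC2=C(C)CC[C@]23O[C@H]1C[C@@]3(C)S(=O)(=O)c1ccccc1
F9 | step 10 | (1S,4S,5S,7S,8S,10R)-1,8-epoxy-10-(phenylsulfonyl)guaian-11-ol | CC(C)(O)[C@H]1C[C@H]2[C@@H](C)CC[C@]23O[C@H]1C[C@@]3(C)S(=O)(=O)c1ccccc1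
F10 | step 12 | (4S,5S,7S,8S)-11-hydroxyguai-1(10)-en-8-yl (diethoxyphosphoryl)acetate | CCOP(=O)(OCC)CC(=O)O[C@H]1CC(C)=C2CC[C@H](C)[C@@H]2C[C@@H]1C(C)(C)O
A1 | alternative 1 | C8 1,3-dithiane bearing the methallyl group, the C7 side chain with the C11 carbinol and the 2-methyl-5-methylenecyclopentyl unit | C=C(C)CC1(SCCCS1)[C@H](C[C@H]2[C@@H](C)CCC2=C)C(C)(C)O
A2 | alternative 1 | (S)-2,2-dimethyl-3-[(2-methyl-5-methylenecyclopentyl)methyl]oxirane (C7–C11 epoxide, guaiane 4S,5S in the ring) | CC1(C)O[C@H]1C[C@H]2[C@@H](C)CCC2=C
A3 | alternative 1 | 1,3-dithiane | C1CSCSC1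
A4 | alternative 1 | methallyl bromide (3-bromo-2-methylprop-1-ene) | C=C(C)CBr
A5 | alternative 2 | 8-hydroxybulnesol 8,11-acetonide | CC1(C)O[C@H]2CC(C)=C3CC[C@H](C)[C@@H]3C[C@@H]2C(C)(C)O1
A6 | alternative 2 | trans-fused eudesmane-8,11-diol acetonide with an equatorial C1 p-toluenesulfonate | Cc1ccc(cc1)S(=O)(=O)O[C@@H]1CC[C@H](C)[C@@H]2C[C@H]3[C@H](C[C@@]12C)OC(C)(C)OC3(C)C
A7 | alternative 3 | 8-hydroxybulnesol bis(triethylsilyl) ether | CC[Si](CC)(CC)O[C@H]1CC(C)=C2CC[C@H](C)[C@@H]2C[C@@H]1C(C)(C)O[Si](CC)(CC)CC
A8 | alternative 3 | (R)-3-methyl-2-{[5-methyl-2-(prop-1-en-2-yl)cyclopent-1-en-1-yl]methyl}-3-(triethylsilyloxy)butanal (C8 aldehyde, C7 stereocentre, guaiane 4S in the ring) | O=C[C@H](CC1=C(C(C)=C)CC[C@@H]1C)C(C)(C)O[Si](CC)(CC)CC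
```
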